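The central ring is cut from the CH2 of its two-carbon bridge. A carboxyl group is placed on the only C–H carbon of that ring, the one between the C–OH carbon and the bridge-bearing carbon. There it first blocks its own position while two 4-(benzyloxy)benzyl groups enter beside the methoxy carbon. It then steers rhodium to the neighbouring C–H (meta to both oxygenated carbons) for a dehydrogenative coupling with 3-(benzyloxy)styrene, and finally leaves as CO2 in the same flask. The precursor is thus a benzoic acid with one free ring position; the product is an (E)-stilbene, which one hydrogenation reduces and debenzylates to the target.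

Key step: step 5

Remark on the chemistry: the target has no stereocentre and no stereogenic double bond, so it is a single achiral compound and no stereocontrol is needed; the (E)-alkene of 9 and 10 disappears in step 6. Compounds 1, 2 and 7 are taken as commercially available.

Step 1
Reactants: 1 methyl 2-hydroxy-4-methoxybenzoate; 2 4-(benzyloxy)benzyl alcohol (2.4 equiv)
Product: 4 methyl 3,5-bis[4-(benzyloxy)benzyl]-2-hydroxy-4-methoxybenzoate, via monobenzyl ester 3 (not isolated)
Conditions: p-TsOH·H2O (10 mol%), HFIP/CH2Cl2, rt to 40 °C, slow addition of 2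
Reagents that add atoms: none
Why: In this dehydrative Friedel–Crafts benzylation the 4-alkoxybenzyl cation from 2 should attack C5 (para to OH, ortho to OMe) and then C3 (between OH and OMe), the only carbons activated by both oxygen donors, because the ester occupies the other position ortho to OH and C6 is meta to both donors.

Step 2
Reactants: 4 methyl 3,5-bis[4-(benzyloxy)benzyl]-2-hydroxy-4-methoxybenzoate
Product: 5 methyl 2-(benzyloxy)-3,5-bis[4-(benzyloxy)benzyl]-4-methoxybenzoate
Conditions: BnBr, K2CO3, TBAI (cat.), DMF, 60 °C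
Reagents that add atoms: benzyl bromide, BrCc1ccccc1
Why: Williamson etherification of the phenoxide should mask the chelated phenol as a benzyl ether that is inert to the oxidative key step and leaves with the other benzyl groups at the end.

Step 3
Reactants: 5 methyl 2-(benzyloxy)-3,5-bis[4-(benzyloxy)benzyl]-4-methoxybenzoate
Product: 6 2-(benzyloxy)-3,5-bis[4-(benzyloxy)benzyl]-4-methoxybenzoic acid
Conditions: LiOH·H2O, THF/MeOH/H2O, 60 °C; then 1 M HCl
Reagents that add atoms: lithium hydroxide, [Li+].[OH-]
Why: Saponification of a benzoate with only one ortho substituent should free the carboxylic acid needed as directing group, while aryl ethers are inert to hydroxide.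

Step 4
Reactants: 7 3-(benzyloxy)benzaldehyde
Product: 8 1-(benzyloxy)-3-vinylbenzene
Conditions: Ph3PCH3Br, KOtBu, THF, 0 °C to rt
Reagents that add atoms: methyltriphenylphosphonium bromide, C[P+](c1ccccc1)(c1ccccc1)c1ccccc1.[Br-]
Why: Wittig methylenation of a non-enolisable aryl aldehyde should give the terminal styrene.

Step 5
Reactants: 6 2-(benzyloxy)-3,5-bis[4-(benzyloxy)benzyl]-4-methoxybenzoic acid; 8 1-(benzyloxy)-3-vinylbenzene (1.5 equiv)
Product: 10 1-(benzyloxy)-2,4-bis[4-(benzyloxy)benzyl]-5-[(E)-2-[3-(benzyloxy)phenyl]ethenyl]-3-methoxybenzene, via ortho-styryl benzoic acid 9 (not isolated)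
Conditions: [Cp*RhCl2]2 (2.5 mol%), AgOAc (3 equiv), DMAc, N2, 120 °C; then 160 °C
Reagents that add atoms: none
Why: Carboxylate-assisted rhodation (concerted metalation–deprotonation) of the only C–H ortho to the carboxylate should give a five-membered rhodacycle, 8 should insert with the aryl group going to its terminal carbon, and syn-β-hydride elimination should release the (E)-styryl acid 9 while Ag(I) reoxidises Rh(I); at the higher temperature the remaining Ag(I) should turn the now doubly ortho-substituted, electron-rich carboxylate into an aryl–silver species that loses CO2 and is protonated by the acetic acid formed. The closest known reaction type is the rhodium(III)-catalysed oxidative ortho-olefination of 2-alkoxybenzoic acids with styrenes followed by protodecarboxylation, a dehydrogenative (Fujiwara–Moritani-type) union of two C–H carbons with the carboxyl as a traceless directing group. No ring is closed and no stereocentre is formed; the (E)-geometry follows from syn-insertion and syn-elimination and is erased in step 6. The step needs site selectivity, which the substrate secures because the second ortho position carries the benzyloxy group and the carboxylate can reach no other sp2 C–H. It also needs olefination to run before decarboxylation, which the two temperature stages and the directed C–H cleavage are expected to secure. Styrenes, unlike acrylates, should not close to a lactone, so the acid stays free for the decarboxylation.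

Step 6
Reactants: 10 1-(benzyloxy)-2,4-bis[4-(benzyloxy)benzyl]-5-[(E)-2-[3-(benzyloxy)phenyl]ethenyl]-3-methoxybenzene
Product: 11 Bulbocodin C, 2,4-bis(4-hydroxybenzyl)-5-[2-(3-hydroxyphenyl)ethyl]-3-methoxyphenol
Conditions: H2 (1 atm), 10% Pd/C, EtOAc/MeOH, rt
Reagents that add atoms: none
Why: Heterogeneous hydrogenation should saturate the stilbene C=C and hydrogenolyse all four O-benzyl ethers in one operation, while the aryl methyl ether and the diarylmethane C–C bonds are inert.

Compound list
1 | methyl 2-hydroxy-4-methoxybenzoate | COC(=O)c1ccc(OC)cc1O | starting material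
2 | 4-(benzyloxy)benzyl alcohol | OCc1ccc(OCc2ccccc2)cc1 | starting material
3 | methyl 5-[4-(benzyloxy)benzyl]-2-hydroxy-4-methoxybenzoate | COC(=O)c1cc(Cc2ccc(OCc3ccccc3)cc2)c(OC)cc1O | intermediate
4 | methyl 3,5-bis[4-(benzyloxy)benzyl]-2-hydroxy-4-methoxybenzoate | COC(=O)c1cc(Cc2ccc(OCc3ccccc3)cc2)c(OC)c(Cc2ccc(OCc3ccccc3)cc2)c1O | intermediate
5 | methyl 2-(benzyloxy)-3,5-bis[4-(benzyloxy)benzyl]-4-methoxybenzoate | COC(=O)c1cc(Cc2ccc(OCc3ccccc3)cc2)c(OC)c(Cc2ccc(OCc3ccccc3)cc2)c1OCc1ccccc1 | intermediate
6 | 2-(benzyloxy)-3,5-bis[4-(benzyloxy)benzyl]-4-methoxybenzoic acid | OC(=O)c1cc(Cc2ccc(OCc3ccccc3)cc2)c(OC)c(Cc2ccc(OCc3ccccc3)cc2)c1OCc1ccccc1 | intermediate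
7 | 3-(benzyloxy)benzaldehyde | O=Cc1cccc(OCc2ccccc2)c1 | starting material
8 | 1-(benzyloxy)-3-vinylbenzene | C=Cc1cccc(OCc2ccccc2)c1 | intermediate
9 | 2-(benzyloxy)-3,5-bis[4-(benzyloxy)benzyl]-6-[(E)-2-[3-(benzyloxy)phenyl]ethenyl]-4-methoxybenzoic acid | OC(=O)c1c(/C=C/c2cccc(OCc3ccccc3)c2)c(Cc2ccc(OCc3ccccc3)cc2)c(OC)c(Cc2ccc(OCc3ccccc3)cc2)c1OCc1ccccc1 | intermediate
10 | 1-(benzyloxy)-2,4-bis[4-(benzyloxy)benzyl]-5-[(E)-2-[3-(benzyloxy)phenyl]ethenyl]-3-methoxybenzene | COc1c(Cc2ccc(OCc3ccccc3)cc2)c(OCc2ccccc2)cc(/C=C/c2cccc(OCc3ccccc3)c2)c1Cc1ccc(OCc2ccccc2)cc1 | intermediate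
11 | Bulbocodin C | COc1c(Cc2ccc(O)cc2)c(O)cc(CCc2cccc(O)c2)c1Cc1ccc(O)cc1 | target

Total step count: 6. Longest linear sequence: 5 (steps 1, 2, 3, 5, 6).

Steps most likely to fail

Step 5. Rhodation and alkene insertion at a C–H flanked by the benzylic substituent may be slow, so that silver-mediated protodecarboxylation of the acid could run ahead of the olefination. The fallback sets out from 6 and replaces C–H metalation by a nitrogen-directed electrophilic bromination of the same carbon. Curtius rearrangement (DPPA, Et3N, toluene, 90 °C) should lead through the acyl azide F1 to the isocyanate F2, which aqueous NaOH in THF hydrolyses to 2-(benzyloxy)-3,5-bis[4-(benzyloxy)benzyl]-4-methoxyaniline F3. NBS in DMF at −20 °C should brominate the only free position ortho to the amino group and give the bromoaniline F4. Diazotisation (NaNO2, aq. HBF4, EtOH, 0 °C) to the diazonium tetrafluoroborate F5 and reduction with H3PO2 removes the nitrogen and gives 1-(benzyloxy)-5-bromo-2,4-bis[4-(benzyloxy)benzyl]-3-methoxybenzene F6. A Mizoroki–Heck reaction of F6 with 8 (Pd(OAc)2, P(o-tol)3, Et3N, DMF, 110 °C) comes back to the route at 10.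

Step 1. The second benzylation, at the crowded carbon between OH and OMe, may lag behind self-condensation of the benzylic alcohol and alkylation of the pendant aryl ether rings. The fallback sets out from 1 and builds the two diarylmethane bonds by cross-coupling. Iodination (NIS, cat. TFA, MeCN, rt) should give methyl 2-hydroxy-3,5-diiodo-4-methoxybenzoate F7, and BnBr/K2CO3 in DMF its benzyl ether, methyl 2-(benzyloxy)-3,5-diiodo-4-methoxybenzoate F8. A twofold Negishi coupling of F8 with 4-(benzyloxy)benzylzinc chloride F9 (from commercial 4-(benzyloxy)benzyl chloride, Zn dust, LiCl, THF) under Pd(OAc)2/SPhos in THF at 50 °C comes back to the route at 5, bypassing 4.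

Step 6. Hydrogenolysis of four benzyl ethers may stall through catalyst poisoning by traces of silver or through adsorption of the polyphenol on the catalyst. The fallback sets out from 10 and separates the two tasks without a metal surface. Diimide (TsNHNH2, NaOAc, THF/H2O, reflux) should reduce only the C=C and give 1-(benzyloxy)-2,4-bis[4-(benzyloxy)benzyl]-5-[2-[3-(benzyloxy)phenyl]ethyl]-3-methoxybenzene F10. BCl3 with pentamethylbenzene as cation scavenger (CH2Cl2, −78 °C) should then cleave the benzyl ethers while the methyl ether survives, and comes back to the route at 11.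

Further compounds
F1 | step 5 | 2-(benzyloxy)-3,5-bis[4-(benzyloxy)benzyl]-4-methoxybenzoyl azide | [N-]=[N+]=NC(=O)c1cc(Cc2ccc(OCc3ccccc3)cc2)c(OC)c(Cc2ccc(OCc3ccccc3)cc2)c1OCc1ccccc1
F2 | step 5 | 2-(benzyloxy)-3,5-bis[4-(benzyloxy)benzyl]-4-methoxyphenyl isocyanate | O=C=Nc1cc(Cc2ccc(OCc3ccccc3)cc2)c(OC)c(Cc2ccc(OCc3ccccc3)cc2)c1OCc1ccccc1
F3 | step 5 | 2-(benzyloxy)-3,5-bis[4-(benzyloxy)benzyl]-4-methoxyaniline | Nc1cc(Cc2ccc(OCc3ccccc3)cc2)c(OC)c(Cc2ccc(OCc3ccccc3)cc2)c1OCc1ccccc1
F4 | step 5 | 2-(benzyloxy)-6-bromo-3,5-bis[4-(benzyloxy)benzyl]-4-methoxyaniline | Nc1c(Br)c(Cc2ccc(OCc3ccccc3)cc2)c(OC)c(Cc2ccc(OCc3ccccc3)cc2)c1OCc1ccccc1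
F5 | step 5 | 2-(benzyloxy)-6-bromo-3,5-bis[4-(benzyloxy)benzyl]-4-methoxybenzenediazonium tetrafluoroborate | N#[N+]c1c(Br)c(Cc2ccc(OCc3ccccc3)cc2)c(OC)c(Cc2ccc(OCc3ccccc3)cc2)c1OCc1ccccc1.F[B-](F)(F)F
F6 | step 5 | 1-(benzyloxy)-5-bromo-2,4-bis[4-(benzyloxy)benzyl]-3-methoxybenzene | COc1c(Cc2ccc(OCc3ccccc3)cc2)c(OCc2ccccc2)cc(Br)c1Cc1ccc(OCc2ccccc2)cc1
F7 | step 1 | methyl 2-hydroxy-3,5-diiodo-4-methoxybenzoate | COC(=O)c1cc(I)c(OC)c(I)c1O
F8 | step 1 | methyl 2-(benzyloxy)-3,5-diiodo-4-methoxybenzoate | COC(=O)c1cc(I)c(OC)c(I)c1OCc1ccccc1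
F9 | step 1 | 4-(benzyloxy)benzylzinc chloride | Cl[Zn]Cc1ccc(OCc2ccccc2)cc1
F10 | step 6 | 1-(benzyloxy)-2,4-bis[4-(benzyloxy)benzyl]-5-[2-[3-(benzyloxy)phenyl]ethyl]-3-methoxybenzene | COc1c(Cc2ccc(OCc3ccccc3)cc2)c(OCc2ccccc2)cc(CCc2cccc(OCc3ccccc3)c2)c1Cc1ccc(OCc2ccccc2)cc1
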